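**Plan**

- Cuts, in retrosynthetic order: the seven O–CH3 bonds (all phenols are carried as methyl ethers); the bond from C6 of ring A (the styryl-bearing dihydrobenzofuran) to the alkene; O1–C7a and C3–C3a of ring A; the bond from the ketone carbon to C6 of ring B; C2–C3 of ring B.
- Enabling feature: in ring A the adjacent benzo carbons C7a and C3a carry O1 and C3, and the C4 oxygen sits next to C3a. A C3a≡C7a aryne bearing that methoxy group therefore takes oxygen at C7a and leaves the carbanion at C3a.
- Forward order: ring B is closed first by carbene C–H insertion and set trans, then joined as its 6-aryl ketone to (S)-4-methoxymandelic acid. Ring A is closed on that hydroxy ketone by the aryne annulation. Deoxygenation, C2 equilibration, Heck coupling and demethylation follow.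
- Stereochemistry: ring B C3 comes from the chiral dirhodium catalyst and its C2 from acid equilibration to trans. Ring A C2 comes from the mandelic acid, steers hydride to C3, and is then inverted to trans. The E-alkene comes from the Heck reaction.

Key step: step 12

Remarks on the chemistry:
- Rh2(PTAD)4 in step 7 is defined as the enantiomer that gives the (3S) centre. The first run shows the sense of induction.
- "B-aryl" below means (2S,3S)-3-(3,5-dimethoxyphenyl)-4-methoxy-2-(4-methoxyphenyl)-2,3-dihydro-1-benzofuran-6-yl.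
- Compounds 1, 4, 6, 8, 16 and 27 are purchased.

**Step 1**
Reactants: 1 3-methoxy-2-(trimethylsilyl)phenyl trifluoromethanesulfonate
Product: 3 5-bromo-3-methoxy-2-(trimethylsilyl)phenyl trifluoromethanesulfonate, via aryl pinacol boronate 2 (not isolated)
Conditions: B2pin2, [Ir(OMe)(cod)]2 (1.5 mol %), 4,4'-di-tert-butyl-2,2'-bipyridine (3 mol %), THF, 60 °C; evaporate; CuBr2 (3 equiv), MeOH/H2O 1:1, 80 °C
Reagents that add atoms: bis(pinacolato)diboron, CC1(C)OB(OC1(C)C)B1OC(C)(C)C(C)(C)O1 (boron unit of 2 only); CuBr2, [Cu+2].[Br-].[Br-]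
Why: Iridium-catalysed arene C–H borylation is sterically governed and should take the only C–H that has no ortho substituent (C5), after which CuBr2 replaces the boronate by bromine in the same flask (borylation/bromodeboronation) under fluoride-free conditions that leave the silyl triflate pair intact.

**Step 2**
Reactants: 4 4-bromo-2,6-dimethoxybenzaldehyde
Product: 5 4-bromo-2-hydroxy-6-methoxybenzaldehyde
Conditions: BCl3 (1.2 equiv), CH2Cl2, −78 → 0 °C; H2O
Reagents that add atoms: none
Why: BCl3 chelated by the aldehyde oxygen cleaves one ortho methyl ether (chelation-controlled mono-demethylation), and the boron chelate so formed protects the second one.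

**Step 3**
Reactants: 5 4-bromo-2-hydroxy-6-methoxybenzaldehyde; 6 4-methoxybenzyl chloride
Product: 7 4-bromo-2-methoxy-6-[(4-methoxybenzyl)oxy]benzaldehyde
Conditions: K2CO3, DMF, 60 °C
Reagents that add atoms: none
Why: Williamson etherification of the phenoxide with a reactive benzylic chloride installs the CH2 that will become C2 of ring B together with its 4-methoxyphenyl group.

**Step 4**
Reactants: 7 4-bromo-2-methoxy-6-[(4-methoxybenzyl)oxy]benzaldehyde; 8 1-bromo-3,5-dimethoxybenzene
Product: 10 {4-bromo-2-methoxy-6-[(4-methoxybenzyl)oxy]phenyl}(3,5-dimethoxyphenyl)methanol (racemic), via 3,5-dimethoxyphenylmagnesium bromide 9 (not isolated)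
Conditions: Mg, THF, 50 °C; then 7, 0 → 25 °C; aq NH4Cl
Reagents that add atoms: Mg, [Mg] (held only in intermediate 9)
Why: Grignard addition to the aldehyde is faster than any exchange with the aryl bromide of 7, and the carbinol centre it creates is removed in the next step.

**Step 5**
Reactants: 10 the diaryl carbinol
Product: 11 {4-bromo-2-methoxy-6-[(4-methoxybenzyl)oxy]phenyl}(3,5-dimethoxyphenyl)methanone
Conditions: Dess–Martin periodinane, CH2Cl2, 25 °C
Reagents that add atoms: none
Why: Dess–Martin oxidation of a secondary diaryl carbinol is reliable for hindered substrates and leaves the benzyl ether and the aryl bromide untouched.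

**Step 6**
Reactants: 11 the diaryl ketone
Product: 12 hydrazone of 11 (C=N–NH2, geometry immaterial)
Conditions: N2H4·H2O (excess), AcOH (cat.), n-BuOH, 110 °C
Reagents that add atoms: hydrazine (as hydrate), NN
Why: Condensation of a ketone with excess hydrazine gives the free hydrazone (the excess suppresses azine formation), and the heat answers the two ortho alkoxy groups that flank the carbonyl group.

**Step 7**
Reactants: 12 the hydrazone
Product: 14 (2R,3S)-6-bromo-3-(3,5-dimethoxyphenyl)-4-methoxy-2-(4-methoxyphenyl)-2,3-dihydro-1-benzofuran (2,3-cis), via diaryldiazomethane 13 (not isolated)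
Conditions: MnO2, CH2Cl2, 0 °C, filter; Rh2(PTAD)4 (dirhodium tetrakis[N-phthaloyl-1-adamantylglycinate], 1 mol %, used as whichever enantiomer delivers 3S), CH2Cl2, 0 → 25 °C
Reagents that add atoms: none
Why: MnO2 dehydrogenates the hydrazone to the diazo compound, whose donor/donor rhodium carbene should insert into the electron-rich benzylic ether C–H five atoms away (intramolecular carbene C–H insertion, preferred over the methoxy C–H) in a concerted step that gives the 2,3-cis ring, the chiral carboxylate ligands setting C3 as S and C2 with it.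

**Step 8**
Reactants: 14 the cis ring B bromide
Product: 15 (2S,3S)-6-bromo-3-(3,5-dimethoxyphenyl)-4-methoxy-2-(4-methoxyphenyl)-2,3-dihydro-1-benzofuran (2,3-trans)
Conditions: BF3·OEt2 (1 equiv), CH2Cl2, 0 → 25 °C
Reagents that add atoms: none
Why: The Lewis acid reversibly ionises the C2–O1 bond to a 4-methoxybenzylic cation that recloses to the less crowded trans isomer (acid-mediated C2 epimerisation), so C2 becomes S under thermodynamic control while C3 is not touched.

**Step 9**
Reactants: 16 (S)-4-methoxymandelic acid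
Product: 17 (S)-2-hydroxy-N-methoxy-2-(4-methoxyphenyl)-N-methylacetamide
Conditions: MeNHOMe·HCl, EDC·HCl, HOBt, N-methylmorpholine, CH2Cl2, 0 → 25 °C
Reagents that add atoms: N,O-dimethylhydroxylamine hydrochloride, CNOC.Cl
Why: Carbodiimide/HOBt amide coupling tolerates the free secondary hydroxyl and proceeds through an active ester that does not racemise the α-hydroxy acid.

**Step 10**
Reactants: 17 the hydroxy Weinreb amide
Product: 18 (S)-N-methoxy-2-(4-methoxyphenyl)-N-methyl-2-[(triethylsilyl)oxy]acetamide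
Conditions: Et3SiCl, imidazole, CH2Cl2, 0 → 25 °C
Reagents that add atoms: chlorotriethylsilane, CC[Si](Cl)(CC)CC
Why: Imidazole-mediated silylation protects the carbinol oxygen as an ether that survives an organomagnesium reagent and is removed by dilute acid.

**Step 11**
Reactants: 15 the trans ring B bromide; 18 the silylated Weinreb amide
Product: 22 (S)-2-hydroxy-2-(4-methoxyphenyl)-1-(B-aryl)ethanone, via aryllithium 19 (not isolated), via arylmagnesium bromide 20 (not isolated), via triethylsilyl ether ketone 21 (not isolated)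
Conditions: n-BuLi, THF, −78 °C; MgBr2·OEt2, −78 °C; 18, −78 → 0 °C; 1 M HCl, THF, 25 °C
Reagents that add atoms: n-butyllithium, [Li]CCCC (lithium of 19 only); MgBr2·OEt2, Br[Mg]Br (magnesium and bromine of 20 only)
Why: Bromine–lithium exchange and transmetalation give a weakly basic aryl Grignard that adds once to the Weinreb amide through its chelated tetrahedral adduct without deprotonating the benzylic α-position, and the acidic work-up releases the ketone and cleaves the silyl ether under non-enolising conditions, so the S centre is kept.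

**Step 12**
Reactants: 22 the (S)-α-hydroxy ketone; 3 the bromo silylaryl triflate
Product: 24 (2S,3S)-6-bromo-3-(B-aryl)-4-methoxy-2-(4-methoxyphenyl)-2,3-dihydro-1-benzofuran-3-ol (drawn as the C3 epimer with the two aryl groups trans; its C3 epimer may accompany it), via 5-bromo-3-methoxybenzyne 23 (not isolated)
Conditions: 3 (3 equiv), CsF (6 equiv), MeCN, 25 °C; 22 added over 4 h
Reagents that add atoms: none
Why: Proposed new method: fluoride removes the silyl group of 3 and triflate departs to give the 3-methoxy aryne 23, the fluoride-hydrogen-bonded hydroxyl oxygen of 22 adds at the aryne carbon remote from the methoxy group (the future C7a), and the aryl anion thereby placed at C3a, stabilised inductively by the neighbouring C4 methoxy group, attacks the ketone to give the 3-alkoxide, which is protonated. The closest known reaction types are the fluoride-induced annulations of arynes with N-sulfonyl α-amino ketones to 3-hydroxyindolines and with salicylates to xanthones. Ring A closes by 5-exo-trig addition of the aryl anion to the carbonyl group. C2 is carried over unchanged from the mandelic acid, whereas the new carbinol centre C3 should form mainly with the B-aryl group anti to the C2 aryl group and is of no consequence because step 13 destroys it. The step needs oxygen, not carbon, to bond at C7a, which the C4 methoxy group secures, and it needs the base-labile benzoin-type centre to survive, which is served by adding 22 slowly to an excess of aryne being generated so that it meets fluoride only briefly.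

**Step 13**
Reactants: 24 the ring A 3-ol
Product: 25 (2R,3S)-6-bromo-3-(B-aryl)-4-methoxy-2-(4-methoxyphenyl)-2,3-dihydro-1-benzofuran (ring A 2,3-cis)
Conditions: Et3SiH (5 equiv), BF3·OEt2 (2 equiv), CH2Cl2, −78 °C; Et3N, then aq NaHCO3 at −78 °C
Reagents that add atoms: none
Why: BF3 ionises the tertiary, doubly benzylic alcohol to a C3 cation stabilised by the two ortho oxygens of the benzo ring, and Et3SiH delivers hydride to the face opposite the C2 aryl group (ionic hydrogenation), which sets C3 as S from either carbinol epimer while the low temperature disfavours loss of the C2 proton and opening of the benzylic C–O bonds.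

**Step 14**
Reactants: 25 the ring A cis bromide
Product: 26 (2S,3S)-6-bromo-3-(B-aryl)-4-methoxy-2-(4-methoxyphenyl)-2,3-dihydro-1-benzofuran (both rings trans)
Conditions: BF3·OEt2 (1 equiv), CH2Cl2, 0 → 25 °C
Reagents that add atoms: none
Why: As in step 8, reversible ionisation of the ring A C2–O1 bond and reclosure moves the 4-methoxyphenyl group to the side opposite the C3 substituent (thermodynamic C2 epimerisation), giving C2 as S without touching C3 or the already trans ring B.

**Step 15**
Reactants: 26 the all-trans bromide; 27 4-methoxystyrene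
Product: 28 heptamethyl ether of the target, (2S,3S)-3-(B-aryl)-4-methoxy-2-(4-methoxyphenyl)-6-[(E)-2-(4-methoxyphenyl)ethenyl]-2,3-dihydro-1-benzofuran
Conditions: Pd(OAc)2 (5 mol %), P(o-tol)3 (10 mol %), Et3N, DMF, 100 °C
Reagents that add atoms: none
Why: Mizoroki–Heck coupling of the aryl bromide at the terminal carbon of the styrene followed by syn β-hydride elimination gives the E-stilbene, and the conditions leave the benzylic stereocentres alone.

**Step 16**
Reactants: 28 the heptamethyl ether
Product: 29 the target, (2S,3S)-3-[(2S,3S)-3-(3,5-dihydroxyphenyl)-4-hydroxy-2-(4-hydroxyphenyl)-2,3-dihydro-1-benzofuran-6-yl]-2-(4-hydroxyphenyl)-6-[(E)-2-(4-hydroxyphenyl)ethenyl]-2,3-dihydro-1-benzofuran-4-ol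
Conditions: BBr3 (14 equiv), CH2Cl2, −78 → 25 °C; MeOH, then H2O
Reagents that add atoms: none
Why: BBr3 cleaves aryl methyl ethers by bromide attack on the O-methyl group of the boron complex, and because both dihydrobenzofurans are already the stable trans isomers any reversible C2–O opening should return the same configuration.

**Compound list**

1 | 3-methoxy-2-(trimethylsilyl)phenyl trifluoromethanesulfonate | COc1cccc(OS(=O)(=O)C(F)(F)F)c1[Si](C)(C)C | starting material
2 | 3-methoxy-5-(4,4,5,5-tetramethyl-1,3,2-dioxaborolan-2-yl)-2-(trimethylsilyl)phenyl trifluoromethanesulfonate | COc1cc(B2OC(C)(C)C(C)(C)O2)cc(OS(=O)(=O)C(F)(F)F)c1[Si](C)(C)C | intermediate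
3 | 5-bromo-3-methoxy-2-(trimethylsilyl)phenyl trifluoromethanesulfonate | COc1cc(Br)cc(OS(=O)(=O)C(F)(F)F)c1[Si](C)(C)C | intermediate
4 | 4-bromo-2,6-dimethoxybenzaldehyde | COc1cc(Br)cc(OC)c1C=O | starting material
5 | 4-bromo-2-hydroxy-6-methoxybenzaldehyde | COc1cc(Br)cc(O)c1C=O | intermediate
6 | 4-methoxybenzyl chloride | COc1ccc(CCl)cc1 | starting material
7 | 4-bromo-2-methoxy-6-[(4-methoxybenzyl)oxy]benzaldehyde | COc1ccc(COc2cc(Br)cc(OC)c2C=O)cc1 | intermediate
8 | 1-bromo-3,5-dimethoxybenzene | COc1cc(Br)cc(OC)c1 | starting material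
9 | 3,5-dimethoxyphenylmagnesium bromide | COc1cc([Mg]Br)cc(OC)c1 | intermediate
10 | {4-bromo-2-methoxy-6-[(4-methoxybenzyl)oxy]phenyl}(3,5-dimethoxyphenyl)methanol, racemic | COc1ccc(COc2cc(Br)cc(OC)c2C(O)c2cc(OC)cc(OC)c2)cc1 | intermediate
11 | {4-bromo-2-methoxy-6-[(4-methoxybenzyl)oxy]phenyl}(3,5-dimethoxyphenyl)methanone | COc1ccc(COc2cc(Br)cc(OC)c2C(=O)c2cc(OC)cc(OC)c2)cc1 | intermediate
12 | hydrazone of 11 | COc1ccc(COc2cc(Br)cc(OC)c2C(=NN)c2cc(OC)cc(OC)c2)cc1 | intermediate
13 | {4-bromo-2-methoxy-6-[(4-methoxybenzyl)oxy]phenyl}(3,5-dimethoxyphenyl)diazomethane | COc1ccc(COc2cc(Br)cc(OC)c2C(=[N+]=[N-])c2cc(OC)cc(OC)c2)cc1 | intermediate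
14 | (2R,3S)-6-bromo-3-(3,5-dimethoxyphenyl)-4-methoxy-2-(4-methoxyphenyl)-2,3-dihydro-1-benzofuran (cis) | Brc1cc(OC)c2c(c1)O[C@@H](c1ccc(OC)cc1)[C@H]2c1cc(OC)cc(OC)c1 | intermediate
15 | (2S,3S)-6-bromo-3-(3,5-dimethoxyphenyl)-4-methoxy-2-(4-methoxyphenyl)-2,3-dihydro-1-benzofuran (trans) | Brc1cc(OC)c2c(c1)O[C@H](c1ccc(OC)cc1)[C@H]2c1cc(OC)cc(OC)c1 | intermediate
16 | (S)-4-methoxymandelic acid | COc1ccc([C@H](O)C(=O)O)cc1 | starting material
17 | (S)-2-hydroxy-N-methoxy-2-(4-methoxyphenyl)-N-methylacetamide | COc1ccc([C@H](O)C(=O)N(C)OC)cc1 | intermediate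
18 | (S)-N-methoxy-2-(4-methoxyphenyl)-N-methyl-2-[(triethylsilyl)oxy]acetamide | COc1ccc([C@H](O[Si](CC)(CC)CC)C(=O)N(C)OC)cc1 | intermediate
19 | B-aryllithium (lithium at C6 of ring B) | [Li]c1cc(OC)c2c(c1)O[C@H](c1ccc(OC)cc1)[C@H]2c1cc(OC)cc(OC)c1 | intermediate
20 | B-arylmagnesium bromide | Br[Mg]c1cc(OC)c2c(c1)O[C@H](c1ccc(OC)cc1)[C@H]2c1cc(OC)cc(OC)c1 | intermediate
21 | (S)-2-(4-methoxyphenyl)-1-(B-aryl)-2-[(triethylsilyl)oxy]ethanone | CC[Si](CC)(CC)O[C@@H](c1ccc(OC)cc1)C(=O)c1cc(OC)c2c(c1)O[C@H](c1ccc(OC)cc1)[C@H]2c1cc(OC)cc(OC)c1 | intermediate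
22 | (S)-2-hydroxy-2-(4-methoxyphenyl)-1-(B-aryl)ethanone | O[C@@H](c1ccc(OC)cc1)C(=O)c1cc(OC)c2c(c1)O[C@H](c1ccc(OC)cc1)[C@H]2c1cc(OC)cc(OC)c1 | intermediate
23 | 5-bromo-3-methoxybenzyne | COC1=CC(Br)=CC#C1 | intermediate
24 | (2S,3S)-6-bromo-3-(B-aryl)-4-methoxy-2-(4-methoxyphenyl)-2,3-dihydro-1-benzofuran-3-ol (C3 epimer with trans aryl groups drawn) | Brc1cc(OC)c2c(c1)O[C@@H](c1ccc(OC)cc1)[C@]2(O)c1cc(OC)c2c(c1)O[C@H](c1ccc(OC)cc1)[C@H]2c1cc(OC)cc(OC)c1 | intermediate
25 | (2R,3S)-6-bromo-3-(B-aryl)-4-methoxy-2-(4-methoxyphenyl)-2,3-dihydro-1-benzofuran (ring A cis) | Brc1cc(OC)c2c(c1)O[C@@H](c1ccc(OC)cc1)[C@H]2c1cc(OC)c2c(c1)O[C@H](c1ccc(OC)cc1)[C@H]2c1cc(OC)cc(OC)c1 | intermediate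
26 | (2S,3S)-6-bromo-3-(B-aryl)-4-methoxy-2-(4-methoxyphenyl)-2,3-dihydro-1-benzofuran (ring A trans) | Brc1cc(OC)c2c(c1)O[C@H](c1ccc(OC)cc1)[C@H]2c1cc(OC)c2c(c1)O[C@H](c1ccc(OC)cc1)[C@H]2c1cc(OC)cc(OC)c1 | intermediate
27 | 4-methoxystyrene | COc1ccc(C=C)cc1 | starting material
28 | heptamethyl ether of the target | COc1ccc(/C=C/c2cc(OC)c3c(c2)O[C@H](c2ccc(OC)cc2)[C@H]3c2cc(OC)c3c(c2)O[C@H](c2ccc(OC)cc2)[C@H]3c2cc(OC)cc(OC)c2)cc1 | intermediate
29 | (2S,3S)-3-[(2S,3S)-3-(3,5-dihydroxyphenyl)-4-hydroxy-2-(4-hydroxyphenyl)-2,3-dihydro-1-benzofuran-6-yl]-2-(4-hydroxyphenyl)-6-[(E)-2-(4-hydroxyphenyl)ethenyl]-2,3-dihydro-1-benzofuran-4-ol | Oc1ccc(/C=C/c2cc(O)c3c(c2)O[C@H](c2ccc(O)cc2)[C@H]3c2cc(O)c3c(c2)O[C@H](c2ccc(O)cc2)[C@H]3c2cc(O)cc(O)c2)cc1 | target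

**Step count and risks**

Total: 16 steps. Longest linear sequence: 13 steps (steps 2–8, then 11–16). Steps 1, 9 and 10 are side branches.

Steps most likely to fail:

1. Step 12 (aryne annulation). Three things may go wrong. Fluoride may enolise the benzoin-type ketone and erode the C2 configuration. The aryl anion may be protonated before it reaches the carbonyl group, leaving only the aryl ether. The aryne may be consumed unproductively. The fallback closes ring A by the same carbene C–H insertion that makes ring B. It sets out from bromide 15 and aldehyde 7. Bromine–lithium exchange of 15 (n-BuLi, THF, −78 °C, giving 19) and addition to 7 would give the diaryl carbinol F1. Dess–Martin oxidation would give the diaryl ketone F2, and hydrazine hydrate in n-BuOH at 110 °C the hydrazone F3. MnO2 would then give the diaryldiazomethane F4, which with Rh2(PTAD)4 (enantiomer chosen for the ring A configuration of 25) should insert into the benzylic ether C–H to give the 2,3-cis ring A. The route is rejoined at 25, with ring A now under catalyst control and steps 9–13 bypassed.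

2. Step 13 (ionic deoxygenation). The C3 cation may lose the C2 proton and aromatise to the benzofuran, which erases the stereochemical relay, or hydride may open a benzylic C2–O bond. The fallback avoids the cation and sets out from 24. Acylation with methyl chlorooxoacetate (DMAP, Et3N, CH2Cl2, 0 °C) would give the tertiary methyl oxalate F5. Bu3SnH and AIBN in toluene at 80 °C (Barton–McCombie-type radical deoxygenation) should then generate the C3 radical, which takes hydrogen from the face opposite the C2 aryl group. The route is rejoined at 25.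

3. Step 16 (sevenfold demethylation). The electron-rich stilbene may be protonated and oligomerise, or the benzylic aryl ethers may open irreversibly under the excess Lewis acid, and partial demethylation may leave mixtures. The fallback moves the Lewis acid step ahead of the alkene and sets out from 26. BBr3 in CH2Cl2 would give the hexaphenol bromide F6, and Ac2O in pyridine the hexaacetate F7. Heck coupling of F7 with 4-acetoxystyrene (Pd(OAc)2, P(o-tol)3, Et3N, DMF, 90 °C) would give the heptaacetate F8. K2CO3 in MeOH at 0 °C would then remove the acetates and arrive at the target 29.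

**Further compounds**

F1 | step 12 | {4-bromo-2-methoxy-6-[(4-methoxybenzyl)oxy]phenyl}(B-aryl)methanol, carbinol epimers | COc1ccc(COc2cc(Br)cc(OC)c2C(O)c2cc(OC)c3c(c2)O[C@H](c2ccc(OC)cc2)[C@H]3c2cc(OC)cc(OC)c2)cc1
F2 | step 12 | {4-bromo-2-methoxy-6-[(4-methoxybenzyl)oxy]phenyl}(B-aryl)methanone | COc1ccc(COc2cc(Br)cc(OC)c2C(=O)c2cc(OC)c3c(c2)O[C@H](c2ccc(OC)cc2)[C@H]3c2cc(OC)cc(OC)c2)cc1
F3 | step 12 | hydrazone of F2 | COc1ccc(COc2cc(Br)cc(OC)c2C(=NN)c2cc(OC)c3c(c2)O[C@H](c2ccc(OC)cc2)[C@H]3c2cc(OC)cc(OC)c2)cc1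
F4 | step 12 | {4-bromo-2-methoxy-6-[(4-methoxybenzyl)oxy]phenyl}(B-aryl)diazomethane | COc1ccc(COc2cc(Br)cc(OC)c2C(=[N+]=[N-])c2cc(OC)c3c(c2)O[C@H](c2ccc(OC)cc2)[C@H]3c2cc(OC)cc(OC)c2)cc1
F5 | step 13 | methyl oxalate of 24 | Brc1cc(OC)c2c(c1)O[C@@H](c1ccc(OC)cc1)[C@]2(OC(=O)C(=O)OC)c1cc(OC)c2c(c1)O[C@H](c1ccc(OC)cc1)[C@H]2c1cc(OC)cc(OC)c1
F6 | step 16 | hexaphenol corresponding to bromide 26 | Brc1cc(O)c2c(c1)O[C@H](c1ccc(O)cc1)[C@H]2c1cc(O)c2c(c1)O[C@H](c1ccc(O)cc1)[C@H]2c1cc(O)cc(O)c1
F7 | step 16 | hexaacetate of F6 | Brc1cc(OC(C)=O)c2c(c1)O[C@H](c1ccc(OC(C)=O)cc1)[C@H]2c1cc(OC(C)=O)c2c(c1)O[C@H](c1ccc(OC(C)=O)cc1)[C@H]2c1cc(OC(C)=O)cc(OC(C)=O)c1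
F8 | step 16 | heptaacetate of the target | CC(=O)Oc1ccc(/C=C/c2cc(OC(C)=O)c3c(c2)O[C@H](c2ccc(OC(C)=O)cc2)[C@H]3c2cc(OC(C)=O)c3c(c2)O[C@H](c2ccc(OC(C)=O)cc2)[C@H]3c2cc(OC(C)=O)cc(OC(C)=O)c2)cc1
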